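**Plan**

- Cuts: (a) the disubstituted CH=CH between the ring A dienynyl chain and the butenolide dienal (Julia–Kocienski); (b) both bonds to the lactone carbonyl carbon, Cα–C(=O) and C(=O)–O(ring), by CO insertion; (c) the alkynyl–acyl bond of the ynone behind the iodoenone; (d) the ring A C(sp2)–C(sp) bond (Sonogashira) and, on ring B, the C-6–C-7 bond and the oxirane C–O bonds.
- Enabling feature: in the furanone ring the carbonyl carbon sits between the α-carbon that carries the epoxy-vinyl arm and the ring oxygen, and this oxygen is the enol oxygen of a ketone at the γ-carbon whose single α-CH2 becomes the exocyclic =CH. The ring is therefore CO plus a (Z)-β-iodo dienone.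
- Forward order: actinol to the ring B epoxy enyne (steps 1–7); C6 enynol to the skipped Weinreb amide (8–11); ynone, then Z-iodoenone (12–13); the butenolide, the only ring built, closes by carbonylation (14); desilylation and oxidation give the dienal (15–16); ring A sulfone from actinol and the same enynol (17–24); the chain is joined last (25).
- Stereochemistry: C-3 (ring B) and C-3' (ring A) come unchanged from (4R,6R)-actinol; C-5 and C-6 come from a Sharpless epoxidation anti to the C-3 silyloxy group; alkene geometry comes from E-selective olefinations, anti hydroiodination, the thermodynamic Z ylidene and a final cis-to-trans equilibration.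

Key step: step 14

Assumption: phosphonates 9 and 26 are taken as purchasable; ring positions are cited with carotenoid locants (C-3, C-5, C-6 on the epoxy ring B, C-3' on ring A), and the ring B hydroxyl stays silylated through the key step.

**Route**

Step 1
Reactants: 1 (4R,6R)-actinol [(4R,6R)-4-hydroxy-2,2,6-trimethylcyclohexanone]
Product: 2 (4R,6R)-4-[(tert-butyldimethylsilyl)oxy]-2,2,6-trimethylcyclohexanone
Conditions: TBSCl, imidazole, DMF, rt
Reagents that add atoms: tert-butyldimethylsilyl chloride, CC(C)(C)[Si](C)(C)Cl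
Why: Imidazole-promoted silyl ether formation on the unhindered secondary alcohol should be clean, and the carbinol centre is not touched.

Step 2
Reactants: 2 silyloxy ketone
Product: 3 (4R)-4-[(tert-butyldimethylsilyl)oxy]-2,6,6-trimethylcyclohex-1-en-1-yl trifluoromethanesulfonate
Conditions: LiN(i-Pr)2, THF, −78 °C; then PhNTf2, −78 °C → rt
Reagents that add atoms: N-phenylbis(trifluoromethanesulfonimide), O=S(=O)(N(c1ccccc1)S(=O)(=O)C(F)(F)F)C(F)(F)F
Why: Enol triflate formation can give only the tetrasubstituted vinyl triflate, because C-6 is the single enolisable position (the other α-carbon is quaternary), and C-4 is unaffected.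

Step 3
Reactants: 3 vinyl triflate; 4 carbon monoxide
Product: 5 methyl (4R)-4-[(tert-butyldimethylsilyl)oxy]-2,6,6-trimethylcyclohex-1-ene-1-carboxylate
Conditions: Pd(OAc)2 (cat.), PPh3, CO (1 atm), MeOH, Et3N, DMF, 60 °C
Reagents that add atoms: methanol, CO
Why: Palladium-catalysed alkoxycarbonylation of a vinyl triflate (zerovalent palladium inserts into the C–OTf bond, CO inserts, methanol cleaves the acyl complex) should install the future C-7 carbon.

Step 4
Reactants: 5 unsaturated ester
Product: 6 {(4R)-4-[(tert-butyldimethylsilyl)oxy]-2,6,6-trimethylcyclohex-1-en-1-yl}methanol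
Conditions: i-Bu2AlH, CH2Cl2, −78 → 0 °C; aq. potassium sodium tartrate work-up
Reagents that add atoms: none
Why: 1,2-Reduction of the conjugated ester by the aluminium hydride (DIBAL reduction) should give the allylic alcohol that directs the epoxidation, with the silyl ether inert.

Step 5
Reactants: 6 allylic alcohol
Product: 7 {(1R,4S,6R)-4-[(tert-butyldimethylsilyl)oxy]-2,2,6-trimethyl-7-oxabicyclo[4.1.0]heptan-1-yl}methanol (oxirane anti to the silyloxy group)
Conditions: Ti(Oi-Pr)4, D-(−)-diethyl tartrate, t-BuOOH, 4 Å molecular sieves, CH2Cl2, −20 °C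
Reagents that add atoms: tert-butyl hydroperoxide, CC(C)(C)OO
Why: Sharpless asymmetric epoxidation delivers oxygen to one alkene face under reagent control, and D-(−)-tartrate is the enantiomer whose delivery falls anti to the C-3 silyloxy group, so both new centres (5R,6R in carotenoid numbering) are set in one syn addition.

Step 6
Reactants: 7 epoxy alcohol
Product: 8 (1S,4S,6R)-4-[(tert-butyldimethylsilyl)oxy]-2,2,6-trimethyl-7-oxabicyclo[4.1.0]heptane-1-carbaldehyde
Conditions: (n-Pr)4N[RuO4] (cat.), N-methylmorpholine N-oxide, 4 Å molecular sieves, CH2Cl2, rt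
Reagents that add atoms: none
Why: Ley–Griffith oxidation is neutral, so the oxirane should survive, and the α-carbon is quaternary, so it cannot epimerise.

Step 7
Reactants: 8 epoxy aldehyde; 9 diethyl [3-(trimethylsilyl)prop-2-yn-1-yl]phosphonate
Product: 11 tert-butyl({(1S,4S,6R)-1-[(1E)-but-1-en-3-yn-1-yl]-2,2,6-trimethyl-7-oxabicyclo[4.1.0]heptan-4-yl}oxy)dimethylsilane (ring B epoxy enyne), via C-silylated enyne 10 (not isolated)
Conditions: 9, LiN(SiMe3)2, THF, −78 °C; then 8, −78 → 0 °C; then K2CO3, MeOH, rt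
Reagents that add atoms: none
Why: Horner–Wadsworth–Emmons olefination of the hindered, non-enolisable aldehyde with the stabilised propargylic phosphonate anion should favour the E-enyne, and carbonate-mediated methanolysis of the alkynyl C–Si bond then frees the terminal alkyne in the same pot while the silyl ether stays on.

Step 8
Reactants: 12 (2E)-3-methylpent-2-en-4-yn-1-ol
Product: 13 tert-butyldimethyl{[(2E)-3-methylpent-2-en-4-yn-1-yl]oxy}silane
Conditions: TBSCl, imidazole, DMF, 0 °C → rt
Reagents that add atoms: tert-butyldimethylsilyl chloride, CC(C)(C)[Si](C)(C)Cl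
Why: Standard silylation of a primary allylic alcohol (silyl ether formation) protects it for the hydroboration and the later organolithium step.

Step 9
Reactants: 13 silylated enynol
Product: 15 (3E)-5-[(tert-butyldimethylsilyl)oxy]-3-methylpent-3-enal, via dienylborane 14 (not isolated)
Conditions: (c-C6H11)2BH (from BH3·SMe2 and cyclohexene), THF, 0 °C; then H2O2, NaH2PO4/Na2HPO4 buffer (pH 7), 0 °C → rt
Reagents that add atoms: hydrogen peroxide, OO
Why: Anti-Markovnikov hydroboration–oxidation of the terminal alkyne relies on the bulky dialkylborane adding syn to the alkyne much faster than to the trisubstituted alkene, and buffered oxidation gives a dienol that should tautomerise by α-protonation to the skipped aldehyde with the E-alkene intact.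

Step 10
Reactants: 15 skipped aldehyde (used crude)
Product: 16 (3E)-5-[(tert-butyldimethylsilyl)oxy]-3-methylpent-3-enoic acid
Conditions: NaClO2, NaH2PO4, 2-methyl-2-butene, t-BuOH/H2O, 0 °C → rt
Reagents that add atoms: sodium chlorite, [Na+].[O-]Cl=O
Why: Pinnick oxidation under buffered conditions with an alkene scavenger for HOCl should convert the labile aldehyde to the acid without moving the double bond or cleaving the silyl ether.

Step 11
Reactants: 16 skipped acid
Product: 17 (3E)-5-[(tert-butyldimethylsilyl)oxy]-N-methoxy-N,3-dimethylpent-3-enamide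
Conditions: MeNHOMe·HCl, EDC·HCl, HOBt, N-methylmorpholine, CH2Cl2, 0 °C → rt
Reagents that add atoms: N,O-dimethylhydroxylamine hydrochloride, CNOC.Cl
Why: Carbodiimide/HOBt amide coupling with a weak base should give the Weinreb amide without pulling the β,γ-alkene into conjugation.

Step 12
Reactants: 11 ring B epoxy enyne; 17 Weinreb amide
Product: 18 (2E,8E)-1-[(tert-butyldimethylsilyl)oxy]-9-{(1S,4S,6R)-4-[(tert-butyldimethylsilyl)oxy]-2,2,6-trimethyl-7-oxabicyclo[4.1.0]heptan-1-yl}-3-methylnona-2,8-dien-6-yn-5-one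
Conditions: n-BuLi, THF, −78 °C; then 17, −78 → −30 °C; aq. NH4Cl
Reagents that add atoms: none
Why: In this Weinreb ketone synthesis the lithium acetylide adds once to the N-methoxy-N-methylamide and the chelated adduct holds until work-up, so the skipped ynone should form without over-addition, carbonyl addition at low temperature outrunning deprotonation of the allylic α-CH2.

Step 13
Reactants: 18 ynone
Product: 19 (2E,6Z,8E)-1-[(tert-butyldimethylsilyl)oxy]-9-{(1S,4S,6R)-4-[(tert-butyldimethylsilyl)oxy]-2,2,6-trimethyl-7-oxabicyclo[4.1.0]heptan-1-yl}-7-iodo-3-methylnona-2,6,8-trien-5-one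
Conditions: NaI, AcOH, MeCN, 0 °C → rt, dark
Reagents that add atoms: sodium iodide, [Na+].[I-]
Why: Conjugate hydroiodination of the ynone puts iodide on the β-alkyne carbon (C-7) and protonates the allenol anti to iodine, which should give the kinetic Z-β-iodoenone with iodine cis to the carbonyl, the weak acid and low temperature sparing the oxirane, the silyl ethers and the skipped alkene.

Step 14
Reactants: 19 (Z)-β-iodo dienone; 4 carbon monoxide
Product: 20 (5Z)-5-[(2E)-4-{[tert-butyl(dimethyl)silyl]oxy}-2-methylbut-2-en-1-ylidene]-3-[(E)-2-{(1S,4S,6R)-4-{[tert-butyl(dimethyl)silyl]oxy}-2,2,6-trimethyl-7-oxabicyclo[4.1.0]heptan-1-yl}ethenyl]furan-2(5H)-one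
Conditions: PdCl2(PPh3)2 (5 mol %), CO (1 atm), Et3N, MeCN, rt → 50 °C
Reagents that add atoms: none
Why: Zerovalent palladium, formed in situ from the divalent palladium precatalyst, adds to the vinyl C–I bond of 19 with retention and CO insertion gives an acylpalladium held cis to the C-5 ketone across the Z double bond; Et3N enolises the ketone toward C-4, its only α-CH2 and an allylic one, and the dienolate oxygen acylates (or the ketone oxygen adds first and C-4 then loses a proton), forming the Cα–C(=O) and C(=O)–O bonds and releasing zerovalent palladium. The closest known reaction type is the palladium-catalysed carbonylative lactonisation of (Z)-β-iodoenones to (Z)-γ-alkylidenebutenolides by enolate-oxygen capture of the acylpalladium. The single ring closes in a 5-exo-trig O-acylation through an in-plane oxygen lone pair, whereas C-acylation from C-4 would be a 5-(enolendo)-exo-trig closure that the planar acyl dienone cannot reach. No stereocentre is created and the three existing ones are remote. The step needs O- over C-acylation, a Z exocyclic alkene and an intact vinyl oxirane: the first follows from the geometry just described, the second from the lower strain of the isomer that keeps the dienyl arm syn to the ring oxygen and away from H-4 under equilibrating basic conditions, and the third from oxidative addition to C–I being much faster than ionisation of the fully substituted, electron-poor vinyl oxirane, with no external nucleophile present to intercept the acyl complex.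

Step 15
Reactants: 20 bis-silyl ylidenebutenolide
Product: 21 (5Z)-5-[(2E)-4-hydroxy-2-methylbut-2-en-1-ylidene]-3-[(E)-2-{(1S,4S,6R)-4-hydroxy-2,2,6-trimethyl-7-oxabicyclo[4.1.0]heptan-1-yl}ethenyl]furan-2(5H)-one
Conditions: Bu4NF, AcOH, THF, 0 °C → rt
Reagents that add atoms: none
Why: Fluoride-mediated desilylation buffered with acetic acid should remove both silyl ethers while the base-sensitive ylidenebutenolide and the oxirane survive.

Step 16
Reactants: 21 butenolide diol
Product: 22 (2E)-4-[(2Z)-4-[(E)-2-{(1S,4S,6R)-4-hydroxy-2,2,6-trimethyl-7-oxabicyclo[4.1.0]heptan-1-yl}ethenyl]-5-oxofuran-2(5H)-ylidene]-3-methylbut-2-enal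
Conditions: MnO2, CH2Cl2, rt
Reagents that add atoms: none
Why: Manganese dioxide oxidation is selective for the allylic (dienylic) primary alcohol and should leave the saturated secondary ring alcohol alone.

Step 17
Reactants: 1 (4R,6R)-actinol
Product: 23 (1R,5R)-3,3,5-trimethyl-4-oxocyclohexyl acetate
Conditions: Ac2O, pyridine, DMAP (cat.), CH2Cl2, rt
Reagents that add atoms: acetic anhydride, CC(=O)OC(C)=O
Why: DMAP-catalysed acetylation puts the ester that the target carries on ring A in place from the start, with no change at the carbinol centre.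

Step 18
Reactants: 23 actinol acetate
Product: 24 (1R)-3,5,5-trimethyl-4-{[(trifluoromethyl)sulfonyl]oxy}cyclohex-3-en-1-yl acetate
Conditions: Tf2O, 2,6-di-tert-butyl-4-methylpyridine, CH2Cl2, 0 °C → rt
Reagents that add atoms: trifluoromethanesulfonic anhydride, O=S(=O)(OS(=O)(=O)C(F)(F)F)C(F)(F)F
Why: Electrophilic enol triflate formation with triflic anhydride and a hindered pyridine tolerates esters, and only C-5 bears an α-hydrogen, so a single vinyl triflate should form with the acetate and its stereocentre intact.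

Step 19
Reactants: 12 (2E)-3-methylpent-2-en-4-yn-1-ol
Product: 25 (2E)-3-methylpent-2-en-4-ynal
Conditions: MnO2, CH2Cl2, rt (solution used directly)
Reagents that add atoms: none
Why: Manganese dioxide oxidation of the allylic alcohol should give the volatile enynal without touching the alkyne or the E geometry.

Step 20
Reactants: 25 enynal; 26 triethyl phosphonoacetate
Product: 27 ethyl (2E,4E)-5-methylhepta-2,4-dien-6-ynoate
Conditions: 26, LiCl, DBU, MeCN, 0 °C → rt
Reagents that add atoms: none
Why: Horner–Wadsworth–Emmons olefination under Masamune–Roush conditions with the stabilised phosphonoacetate anion should give the E-enoate and is mild enough for the terminal alkyne.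

Step 21
Reactants: 27 dienynoate
Product: 28 (2E,4E)-5-methylhepta-2,4-dien-6-yn-1-ol
Conditions: i-Bu2AlH, CH2Cl2, −78 °C; aq. potassium sodium tartrate work-up
Reagents that add atoms: none
Why: DIBAL 1,2-reduction of the conjugated ester should give the allylic alcohol without reducing the dienyne.

Step 22
Reactants: 24 ring A acetoxy triflate; 28 dienynol
Product: 29 (1R)-4-[(3E,5E)-7-hydroxy-3-methylhepta-3,5-dien-1-yn-1-yl]-3,5,5-trimethylcyclohex-3-en-1-yl acetate
Conditions: Pd(PPh3)4 (cat.), CuI (cat.), i-Pr2NH, DMF, rt → 50 °C, degassed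
Reagents that add atoms: none
Why: Sonogashira coupling (oxidative addition of zerovalent palladium to the vinyl triflate, copper acetylide transmetallation, reductive elimination) should join ring A to the dienyne, and the amine base tolerates the acetate and the free alcohol.

Step 23
Reactants: 29 ring A dienynol
Product: 30 (1R)-4-[(3E,5E)-7-(1,3-benzothiazol-2-ylsulfanyl)-3-methylhepta-3,5-dien-1-yn-1-yl]-3,5,5-trimethylcyclohex-3-en-1-yl acetate
Conditions: 2-mercaptobenzothiazole, PPh3, DIAD, THF, 0 °C
Reagents that add atoms: 2-mercaptobenzothiazole, Sc1nc2ccccc2s1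
Why: Mitsunobu thioetherification of the primary allylic alcohol with the acidic heteroaryl thiol should proceed by direct SN2 displacement without allylic transposition.

Step 24
Reactants: 30 benzothiazolyl sulfide
Product: 31 (1R)-4-[(3E,5E)-7-(1,3-benzothiazol-2-ylsulfonyl)-3-methylhepta-3,5-dien-1-yn-1-yl]-3,5,5-trimethylcyclohex-3-en-1-yl acetate
Conditions: H2O2 (30 %), (NH4)6Mo7O24·4H2O (cat.), EtOH, 0 °C → rt
Reagents that add atoms: hydrogen peroxide, OO
Why: Molybdate-catalysed peroxide oxidation of the sulfide to the sulfone is chemoselective because sulfur is far more nucleophilic toward the peroxomolybdate than the conjugated dienyne or the ring alkene.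

Step 25
Reactants: 22 butenolide dienal; 31 ring A sulfone
Product: 33 pyrrhoxanthin, the (3S,5R,6S,3'R) target, via cis-olefin isomer 32 (not isolated)
Conditions: NaN(SiMe3)2 added to 22 + 31, THF, −78 °C → rt; then C6H6, rt, diffuse daylight
Reagents that add atoms: none
Why: In this Julia–Kocienski olefination the metalated benzothiazolyl sulfone adds to the aldehyde and Smiles rearrangement with loss of SO2 and benzothiazolone forms the last C=C bond, the expected cis-rich kinetic mixture at this unhindered disubstituted alkene relaxing to the all-trans polyene on equilibration, while deprotonation of the doubly activated sulfone CH2 at −78 °C is much faster than enolisation of the acetate or attack on the butenolide.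

**Compound list**

1 | (4R,6R)-4-hydroxy-2,2,6-trimethylcyclohexanone, (4R,6R)-actinol | O[C@@H]1C[C@@H](C)C(=O)C(C)(C)C1 | starting material
2 | (4R,6R)-4-[(tert-butyldimethylsilyl)oxy]-2,2,6-trimethylcyclohexanone | CC(C)(C)[Si](C)(C)O[C@@H]1C[C@@H](C)C(=O)C(C)(C)C1 | intermediate
3 | (4R)-4-[(tert-butyldimethylsilyl)oxy]-2,6,6-trimethylcyclohex-1-en-1-yl trifluoromethanesulfonate | CC(C)(C)[Si](C)(C)O[C@@H]1CC(C)=C(OS(=O)(=O)C(F)(F)F)C(C)(C)C1 | intermediate
4 | carbon monoxide | [C-]#[O+] | starting material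
5 | methyl (4R)-4-[(tert-butyldimethylsilyl)oxy]-2,6,6-trimethylcyclohex-1-ene-1-carboxylate | CC(C)(C)[Si](C)(C)O[C@@H]1CC(C)=C(C(=O)OC)C(C)(C)C1 | intermediate
6 | {(4R)-4-[(tert-butyldimethylsilyl)oxy]-2,6,6-trimethylcyclohex-1-en-1-yl}methanol | CC(C)(C)[Si](C)(C)O[C@@H]1CC(C)=C(CO)C(C)(C)C1 | intermediate
7 | {(1R,4S,6R)-4-[(tert-butyldimethylsilyl)oxy]-2,2,6-trimethyl-7-oxabicyclo[4.1.0]heptan-1-yl}methanol | OC[C@@]12O[C@]1(C)C[C@@H](O[Si](C)(C)C(C)(C)C)CC2(C)C | intermediate
8 | (1S,4S,6R)-4-[(tert-butyldimethylsilyl)oxy]-2,2,6-trimethyl-7-oxabicyclo[4.1.0]heptane-1-carbaldehyde | O=C[C@@]12O[C@]1(C)C[C@@H](O[Si](C)(C)C(C)(C)C)CC2(C)C | intermediate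
9 | diethyl [3-(trimethylsilyl)prop-2-yn-1-yl]phosphonate | CCOP(=O)(CC#C[Si](C)(C)C)OCC | starting material
10 | tert-butyldimethyl({(1S,4S,6R)-2,2,6-trimethyl-1-[(1E)-4-(trimethylsilyl)but-1-en-3-yn-1-yl]-7-oxabicyclo[4.1.0]heptan-4-yl}oxy)silane | C[Si](C)(C)C#C/C=C/[C@@]12O[C@]1(C)C[C@@H](O[Si](C)(C)C(C)(C)C)CC2(C)C | intermediate
11 | tert-butyl({(1S,4S,6R)-1-[(1E)-but-1-en-3-yn-1-yl]-2,2,6-trimethyl-7-oxabicyclo[4.1.0]heptan-4-yl}oxy)dimethylsilane | C#C/C=C/[C@@]12O[C@]1(C)C[C@@H](O[Si](C)(C)C(C)(C)C)CC2(C)C | intermediate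
12 | (2E)-3-methylpent-2-en-4-yn-1-ol | C#C/C(C)=C/CO | starting material
13 | tert-butyldimethyl{[(2E)-3-methylpent-2-en-4-yn-1-yl]oxy}silane | C#C/C(C)=C/CO[Si](C)(C)C(C)(C)C | intermediate
14 | {(1E,3E)-5-[(tert-butyldimethylsilyl)oxy]-3-methylpenta-1,3-dien-1-yl}dicyclohexylborane | CC(C)(C)[Si](C)(C)OC/C=C(C)/C=C/B(C1CCCCC1)C1CCCCC1 | intermediate
15 | (3E)-5-[(tert-butyldimethylsilyl)oxy]-3-methylpent-3-enal | O=CC/C(C)=C/CO[Si](C)(C)C(C)(C)C | intermediate
16 | (3E)-5-[(tert-butyldimethylsilyl)oxy]-3-methylpent-3-enoic acid | OC(=O)C/C(C)=C/CO[Si](C)(C)C(C)(C)C | intermediate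
17 | (3E)-5-[(tert-butyldimethylsilyl)oxy]-N-methoxy-N,3-dimethylpent-3-enamide | CON(C)C(=O)C/C(C)=C/CO[Si](C)(C)C(C)(C)C | intermediate
18 | (2E,8E)-1-[(tert-butyldimethylsilyl)oxy]-9-{(1S,4S,6R)-4-[(tert-butyldimethylsilyl)oxy]-2,2,6-trimethyl-7-oxabicyclo[4.1.0]heptan-1-yl}-3-methylnona-2,8-dien-6-yn-5-one | CC(C)(C)[Si](C)(C)OC/C=C(C)/CC(=O)C#C/C=C/[C@@]12O[C@]1(C)C[C@@H](O[Si](C)(C)C(C)(C)C)CC2(C)C | intermediate
19 | (2E,6Z,8E)-1-[(tert-butyldimethylsilyl)oxy]-9-{(1S,4S,6R)-4-[(tert-butyldimethylsilyl)oxy]-2,2,6-trimethyl-7-oxabicyclo[4.1.0]heptan-1-yl}-7-iodo-3-methylnona-2,6,8-trien-5-one | CC(C)(C)[Si](C)(C)OC/C=C(C)/CC(=O)/C=C(I)/C=C/[C@@]12O[C@]1(C)C[C@@H](O[Si](C)(C)C(C)(C)C)CC2(C)C | intermediate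
20 | (5Z)-5-[(2E)-4-{[tert-butyl(dimethyl)silyl]oxy}-2-methylbut-2-en-1-ylidene]-3-[(E)-2-{(1S,4S,6R)-4-{[tert-butyl(dimethyl)silyl]oxy}-2,2,6-trimethyl-7-oxabicyclo[4.1.0]heptan-1-yl}ethenyl]furan-2(5H)-one | CC(C)(C)[Si](C)(C)OC/C=C(C)/C=C1C=C(/C=C/[C@@]23O[C@]2(C)C[C@@H](O[Si](C)(C)C(C)(C)C)CC3(C)C)C(=O)O/1 | intermediate
21 | (5Z)-5-[(2E)-4-hydroxy-2-methylbut-2-en-1-ylidene]-3-[(E)-2-{(1S,4S,6R)-4-hydroxy-2,2,6-trimethyl-7-oxabicyclo[4.1.0]heptan-1-yl}ethenyl]furan-2(5H)-one | OC/C=C(C)/C=C1C=C(/C=C/[C@@]23O[C@]2(C)C[C@@H](O)CC3(C)C)C(=O)O/1 | intermediate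
22 | (2E)-4-[(2Z)-4-[(E)-2-{(1S,4S,6R)-4-hydroxy-2,2,6-trimethyl-7-oxabicyclo[4.1.0]heptan-1-yl}ethenyl]-5-oxofuran-2(5H)-ylidene]-3-methylbut-2-enal | O=C/C=C(C)/C=C1C=C(/C=C/[C@@]23O[C@]2(C)C[C@@H](O)CC3(C)C)C(=O)O/1 | intermediate
23 | (1R,5R)-3,3,5-trimethyl-4-oxocyclohexyl acetate | CC(=O)O[C@@H]1C[C@@H](C)C(=O)C(C)(C)C1 | intermediate
24 | (1R)-3,5,5-trimethyl-4-{[(trifluoromethyl)sulfonyl]oxy}cyclohex-3-en-1-yl acetate | CC(=O)O[C@@H]1CC(C)=C(OS(=O)(=O)C(F)(F)F)C(C)(C)C1 | intermediate
25 | (2E)-3-methylpent-2-en-4-ynal | C#C/C(C)=C/C=O | intermediate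
26 | triethyl phosphonoacetate | CCOC(=O)CP(=O)(OCC)OCC | starting material
27 | ethyl (2E,4E)-5-methylhepta-2,4-dien-6-ynoate | C#C/C(C)=C/C=C/C(=O)OCC | intermediate
28 | (2E,4E)-5-methylhepta-2,4-dien-6-yn-1-ol | C#C/C(C)=C/C=C/CO | intermediate
29 | (1R)-4-[(3E,5E)-7-hydroxy-3-methylhepta-3,5-dien-1-yn-1-yl]-3,5,5-trimethylcyclohex-3-en-1-yl acetate | CC(=O)O[C@@H]1CC(C)=C(C#C/C(C)=C/C=C/CO)C(C)(C)C1 | intermediate
30 | (1R)-4-[(3E,5E)-7-(1,3-benzothiazol-2-ylsulfanyl)-3-methylhepta-3,5-dien-1-yn-1-yl]-3,5,5-trimethylcyclohex-3-en-1-yl acetate | CC(=O)O[C@@H]1CC(C)=C(C#C/C(C)=C/C=C/CSc2nc3ccccc3s2)C(C)(C)C1 | intermediate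
31 | (1R)-4-[(3E,5E)-7-(1,3-benzothiazol-2-ylsulfonyl)-3-methylhepta-3,5-dien-1-yn-1-yl]-3,5,5-trimethylcyclohex-3-en-1-yl acetate | CC(=O)O[C@@H]1CC(C)=C(C#C/C(C)=C/C=C/CS(=O)(=O)c2nc3ccccc3s2)C(C)(C)C1 | intermediate
32 | isomer of 33 with a cis geometry at the double bond formed in step 25, all else as in 33 | CC(=O)O[C@@H]1CC(C)=C(C#C/C(C)=C/C=C/C=C\C=C(C)\C=C2C=C(/C=C/[C@@]34O[C@]3(C)C[C@@H](O)CC4(C)C)C(=O)O\2)C(C)(C)C1 | intermediate
33 | pyrrhoxanthin, (3S,5R,6S,3'R): ring A (3'R)-acetoxy-7',8'-didehydro end group, all-E polyene, (Z)-ylidenebutenolide, ring B (3S,5R,6S)-5,6-epoxy-3-hydroxy end group | CC(=O)O[C@@H]1CC(C)=C(C#C/C(C)=C/C=C/C=C/C=C(C)/C=C2C=C(/C=C/[C@@]34O[C@]3(C)C[C@@H](O)CC4(C)C)C(=O)O/2)C(C)(C)C1 | target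

**Summary and risks**

Total step count: 25. Longest linear sequence: 13 steps from actinol (steps 1–7, 12–16, 25).

Steps most likely to fail:

1. Step 14 (carbonylative lactonisation). Capture of the acylpalladium by the enolate oxygen may be too slow, so that hydrodeiodination or oligomerisation takes over, or zerovalent palladium may ionise the vinyl oxirane. The fallback sets out from 19 and runs the same CO insertion with water as the nucleophile (Pd(OAc)2, PPh3, CO, H2O, NaOAc, DMF). The resulting Z-keto acid should close to its pseudo-acid form, 5-hydroxy-5-[(2E)-4-(silyloxy)-2-methylbut-2-en-1-yl]butenolide F1 (both C-5 epimers). Dehydration of this lactol toward the doubly activated exocyclic CH2 (MsCl, Et3N, CH2Cl2, 0 °C) would return the route at 20.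

2. Step 13 (hydroiodination). Acid may rearrange the oxirane to the furanoid 5,8-oxide, the skipped alkene may migrate into conjugation with the ketone, or iodide may equilibrate the Z-iodoenone. The fallback avoids acid and sets out from 11 and 15. The lithium acetylide of 11 (n-BuLi, THF, −78 °C) would add to aldehyde 15 to give propargylic alcohol F2 (both carbinol epimers). Alkoxide-directed trans-hydroalumination with NaAlH2(OCH2CH2OMe)2 (THF, −78 → 0 °C) followed by I2 at −78 °C should give the (Z)-iodo allylic alcohol F3 with iodine on the carbon remote from the carbinol. MnO2 oxidation of the allylic alcohol would return the route at 19.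

3. Step 25 (Julia–Kocienski olefination). Base may degrade the ylidenebutenolide aldehyde, the sulfone anion may self-condense, or the cis/trans mixture may not equilibrate cleanly. The fallback sets out from 29, which with PPh3·HBr (MeOH/CH2Cl2, rt) should give the allylic triphenylphosphonium bromide F4. A Wittig reaction of F4 with 22 in 1,2-epoxybutane/EtOH (the epoxide acting as a neutral HBr scavenger, no strong base), followed by the same equilibration in benzene, would return the route at 33.

**Further compounds**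

F1 | step 14 | 5-[(2E)-4-{[tert-butyl(dimethyl)silyl]oxy}-2-methylbut-2-en-1-yl]-3-[(E)-2-{(1S,4S,6R)-4-{[tert-butyl(dimethyl)silyl]oxy}-2,2,6-trimethyl-7-oxabicyclo[4.1.0]heptan-1-yl}ethenyl]-5-hydroxyfuran-2(5H)-one (C-5 epimers) | CC(C)(C)[Si](C)(C)OC/C=C(C)/CC1(O)C=C(/C=C/[C@@]23O[C@]2(C)C[C@@H](O[Si](C)(C)C(C)(C)C)CC3(C)C)C(=O)O1
F2 | step 13 | (2E,8E)-1-[(tert-butyldimethylsilyl)oxy]-9-{(1S,4S,6R)-4-[(tert-butyldimethylsilyl)oxy]-2,2,6-trimethyl-7-oxabicyclo[4.1.0]heptan-1-yl}-3-methylnona-2,8-dien-6-yn-5-ol (C-5 epimers) | CC(C)(C)[Si](C)(C)OC/C=C(C)/CC(O)C#C/C=C/[C@@]12O[C@]1(C)C[C@@H](O[Si](C)(C)C(C)(C)C)CC2(C)C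
F3 | step 13 | (2E,6Z,8E)-1-[(tert-butyldimethylsilyl)oxy]-9-{(1S,4S,6R)-4-[(tert-butyldimethylsilyl)oxy]-2,2,6-trimethyl-7-oxabicyclo[4.1.0]heptan-1-yl}-7-iodo-3-methylnona-2,6,8-trien-5-ol (C-5 epimers) | CC(C)(C)[Si](C)(C)OC/C=C(C)/CC(O)/C=C(I)/C=C/[C@@]12O[C@]1(C)C[C@@H](O[Si](C)(C)C(C)(C)C)CC2(C)C
F4 | step 25 | {(2E,4E)-7-[(4R)-4-acetoxy-2,6,6-trimethylcyclohex-1-en-1-yl]-5-methylhepta-2,4-dien-6-yn-1-yl}triphenylphosphonium bromide | CC(=O)O[C@@H]1CC(C)=C(C#C/C(C)=C/C=C/C[P+](c2ccccc2)(c2ccccc2)c2ccccc2)C(C)(C)C1.[Br-]
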